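**Retrosynthetic overview**
1. Dihydropyran (last ring): the target is opened to its isomer, the internal alkynol ArCH(OH)-CH(CH2OAc)-CH2-C≡C-(benzofuran-2-yl). The O-C6 bond and the branched C5 are made together by an alkyne-to-vinylidene 1,2-carbon shift at ruthenium, followed by O-H addition.
2. Furan ring of the benzofuran (second ring): a terminal 1,3-diyne plus 4-bromo-2,5-dihydroxyacetophenone (Sonogashira coupling, then 5-endo-dig closure).
3. Diyne: a terminal alkyne plus silyl-protected bromoacetylene (Cadiot-Chodkiewicz). The primary acetate is placed by a lipase.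
4. Both stereocentres: a cis-β-lactone (first, temporary ring) from vanillin and pent-4-ynoyl chloride, opened reductively to the syn-1,3-diol.
5. Vanillin comes from catechol, MeI and glyoxylic acid. The bromoketone comes from 1,4-benzoquinone, HBr and AcOH.

Assumption: O-trimethylsilylquinine is taken to give the (3R,4R)-lactone, by analogy with quinine-catalysed ketene-aldehyde additions; if the sense is opposite, the pseudoenantiomer O-trimethylsilylquinidine is used.

**Step 1**
Reactants: 1 catechol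
Product: 2 guaiacol (2-methoxyphenol)
Conditions: MeI (1.0 equiv), K2CO3 (1.0 equiv), acetone, reflux (1 in 1.5-fold excess)
Reagents that add atoms: iodomethane CI
Why: Williamson mono-O-methylation; the excess of catechol and one equivalent of base hold the reaction at the monoether.

**Step 2**
Reactants: 2 guaiacol; 3 glyoxylic acid
Product: 6 vanillin (4-hydroxy-3-methoxybenzaldehyde), via vanillylmandelic acid 4 (not isolated), via aryl glyoxylic acid 5 (not isolated)
Conditions: 3 (50% aq), NaOH, H2O, 30 °C; then CuSO4 (5 mol %), air, 95 °C; then H2SO4 to pH 3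
Reagents that add atoms: none
Why: Phenoxide hydroxyalkylation para to OH, followed by aerobic oxidation and decarboxylation of the α-keto acid (the glyoxylic acid route to vanillin).

**Step 3**
Reactants: 6 vanillin; 7 pent-4-ynoyl chloride (two molecules are incorporated)
Product: 10 2-methoxy-4-[(2R,3R)-4-oxo-3-(prop-2-yn-1-yl)oxetan-2-yl]phenyl pent-4-ynoate, via aryl ester 8 (not isolated), via propargylketene 9 (not isolated)
Conditions: 7 (1.05 equiv), i-Pr2NEt, CH2Cl2, 0 °C, 15 min; then O-trimethylsilylquinine (15 mol %), LiClO4 (1 equiv), CH2Cl2/Et2O, -78 °C, 7 (2 equiv, syringe pump), i-Pr2NEt (2.5 equiv), to -40 °C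
Reagents that add atoms: none
Why: Acyl halide-aldehyde cyclocondensation (catalytic asymmetric ketene-aldehyde aldol-lactonisation): in-situ O-acylation masks the phenol and makes the aldehyde more electrophilic, the alkaloid-bound enolate adds through a closed Li-organised transition state to give the cis lactone, and the alkaloid face-shielding sets both centres as (3R,4R).

**Step 4**
Reactants: 10 cis-β-lactone
Product: 11 (1R,2S)-1-(4-hydroxy-3-methoxyphenyl)-2-(prop-2-yn-1-yl)propane-1,3-diol
Conditions: LiBH4 (3 equiv), THF, MeOH (1 equiv), 0 °C to rt; then H2O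
Reagents that add atoms: none
Why: Hydride reduction with acyl-oxygen cleavage opens the lactone to the syn-1,3-diol without touching either stereocentre, and removes the sacrificial aryl ester in the same operation.

**Step 5**
Reactants: 11 triol
Product: 12 (2S,3R)-3-hydroxy-3-(4-hydroxy-3-methoxyphenyl)-2-(prop-2-yn-1-yl)propyl acetate
Conditions: immobilised Candida antarctica lipase B, vinyl acetate (3 equiv), MTBE, 30 °C
Reagents that add atoms: vinyl acetate C=COC(C)=O
Why: Lipase transesterification acylates only the primary aliphatic OH; phenols and the doubly hindered secondary benzylic OH are not accepted.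

**Step 6**
Reactants: 12 alkyne monoacetate; 13 (bromoethynyl)triisopropylsilane (bromoacetylene carrying a triisopropylsilyl protecting group)
Product: 14 (2S,3R)-3-hydroxy-3-(4-hydroxy-3-methoxyphenyl)-2-[5-(triisopropylsilyl)penta-2,4-diyn-1-yl]propyl acetate
Conditions: 13 (1.2 equiv), CuCl (10 mol %), NH2OH·HCl (30 mol %), 30% aq n-BuNH2, CH2Cl2, 0 °C, 30 min
Reagents that add atoms: none
Why: Cadiot-Chodkiewicz coupling; the bulky silyl group survives the amine, the reducing medium protects the phenol, and the short cold contact spares the acetate.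

**Step 7**
Reactants: 15 1,4-benzoquinone
Product: 16 2-bromobenzene-1,4-diol
Conditions: 48% aq HBr (1.2 equiv), Et2O, 0 °C to rt
Reagents that add atoms: hydrogen bromide Br
Why: Conjugate (1,4-) hydrobromination of the quinone followed by enolisation to the hydroquinone.

**Step 8**
Reactants: 16 2-bromobenzene-1,4-diol
Product: 17 1-(4-bromo-2,5-dihydroxyphenyl)ethan-1-one
Conditions: AcOH (1.5 equiv), BF3·OEt2 (4 equiv), 95 °C, 3 h; then H2O
Reagents that add atoms: acetic acid CC(=O)O
Why: Nencki/Fries-type C-acylation ortho to an OH; bromine directs the acyl group to its para position, and the position between Br and OH is blocked sterically.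

**Step 9**
Reactants: 14 silyl diyne; 17 bromoketone
Product: 20 (2S,3R)-2-[3-(6-acetyl-5-hydroxy-1-benzofuran-2-yl)prop-2-yn-1-yl]-3-hydroxy-3-(4-hydroxy-3-methoxyphenyl)propyl acetate, via terminal diyne 18 (not isolated), via alkynylphenol 19 (not isolated)
Conditions: TBAF (1.05 equiv), THF, 0 °C, 15 min; then 17 (1.0 equiv), Pd(PhCN)2Cl2 (3 mol %), [HP(t-Bu)3]BF4 (6 mol %), CuI (5 mol %), i-Pr2NH, 25 to 55 °C
Reagents that add atoms: none
Why: Fluoride desilylation, Sonogashira coupling of the acetyl-activated aryl bromide, and CuI/amine-promoted 5-endo-dig addition of the ortho OH to the proximal alkyne; only the OH next to bromine can close, which fixes the 6-acetyl-5-hydroxy pattern.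

**Step 10**
Reactants: 20 internal alkynol
Product: 21 propolis-benzofuran A, [(2R,3S)-5-(6-acetyl-5-hydroxy-1-benzofuran-2-yl)-2-(4-hydroxy-3-methoxyphenyl)-3,4-dihydro-2H-pyran-3-yl]methyl acetate
Conditions: CpRuCl(dppe) [(C5H5)RuCl(Ph2PCH2CH2PPh2)] (10 mol %), Na[B(3,5-(CF3)2C6H3)4] (12 mol %), 2,6-lutidine (20 mol %), PhCl, 110 °C, Ar
Reagents that add atoms: none
Why: Proposed new method: endo-cycloisomerisation of an internal alkynol through a disubstituted ruthenium vinylidene; chloride abstraction gives the 16-electron cation [CpRu(dppe)]+ (divalent ruthenium), which binds the alkyne and, being electron-rich and a poor π-acid, relaxes by 1,2-migration of the benzofuranyl group (or of the CH2 group, with the same result) to catalyst-bound [Ru]=C=C(benzofuranyl)(CH2R); the electrophilic α-carbon is captured by the only free aliphatic OH through a six-membered transition state, and lutidine-shuttled protonolysis of the Ru-C bond releases the O-CH=C(benzofuranyl) enol ether, so the linear C-C≡C-aryl skeleton becomes branched while both sp3 stereocentres stay untouched (the trans-(2R,3S) product is also the thermodynamic isomer); the closest known reaction types are the Ru-, Rh- and W-catalysed endo-cycloisomerisation of terminal pent-4-yn-1-ols to 3,4-dihydro-2H-pyrans (vinylidene by 1,2-H shift) and the [CpRu(dppe)]+-mediated internal-alkyne-to-vinylidene rearrangement that converts 2-alkynylanilides into 3-substituted indoles; new here are the aliphatic O-nucleophile, the six-membered enol ether and the heteroaryl/alkyl alkyne.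

**Compound list**
1 | catechol (benzene-1,2-diol) | Oc1ccccc1O | starting material
2 | guaiacol (2-methoxyphenol) | COc1ccccc1O | intermediate
3 | glyoxylic acid | O=CC(=O)O | starting material
4 | vanillylmandelic acid (racemic, not isolated) | COc1cc(C(O)C(=O)O)ccc1O | intermediate
5 | (4-hydroxy-3-methoxyphenyl)glyoxylic acid (not isolated) | COc1cc(C(=O)C(=O)O)ccc1O | intermediate
6 | vanillin | COc1cc(C=O)ccc1O | intermediate
7 | pent-4-ynoyl chloride | C#CCCC(=O)Cl | starting material
8 | 4-formyl-2-methoxyphenyl pent-4-ynoate (not isolated) | C#CCCC(=O)Oc1ccc(C=O)cc1OC | intermediate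
9 | (prop-2-yn-1-yl)ketene (not isolated) | C#CCC=C=O | intermediate
10 | 2-methoxy-4-[(2R,3R)-4-oxo-3-(prop-2-yn-1-yl)oxetan-2-yl]phenyl pent-4-ynoate (cis-β-lactone) | O=C1O[C@@H](c2ccc(OC(=O)CCC#C)c(OC)c2)[C@H]1CC#C | intermediate
11 | (1R,2S)-1-(4-hydroxy-3-methoxyphenyl)-2-(prop-2-yn-1-yl)propane-1,3-diol | COc1cc([C@H](O)[C@H](CO)CC#C)ccc1O | intermediate
12 | (2S,3R)-3-hydroxy-3-(4-hydroxy-3-methoxyphenyl)-2-(prop-2-yn-1-yl)propyl acetate | COc1cc([C@H](O)[C@H](COC(C)=O)CC#C)ccc1O | intermediate
13 | (bromoethynyl)triisopropylsilane (silyl-protected bromoacetylene) | BrC#C[Si](C(C)C)(C(C)C)C(C)C | starting material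
14 | (2S,3R)-3-hydroxy-3-(4-hydroxy-3-methoxyphenyl)-2-[5-(triisopropylsilyl)penta-2,4-diyn-1-yl]propyl acetate | COc1cc([C@H](O)[C@H](COC(C)=O)CC#CC#C[Si](C(C)C)(C(C)C)C(C)C)ccc1O | intermediate
15 | 1,4-benzoquinone | O=C1C=CC(=O)C=C1 | starting material
16 | 2-bromobenzene-1,4-diol | Oc1ccc(O)c(Br)c1 | intermediate
17 | 1-(4-bromo-2,5-dihydroxyphenyl)ethan-1-one | CC(=O)c1cc(O)c(Br)cc1O | intermediate
18 | (2S,3R)-3-hydroxy-3-(4-hydroxy-3-methoxyphenyl)-2-(penta-2,4-diyn-1-yl)propyl acetate (not isolated) | COc1cc([C@H](O)[C@H](COC(C)=O)CC#CC#C)ccc1O | intermediate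
19 | (2S,3R)-2-[5-(4-acetyl-2,5-dihydroxyphenyl)penta-2,4-diyn-1-yl]-3-hydroxy-3-(4-hydroxy-3-methoxyphenyl)propyl acetate (not isolated) | COc1cc([C@H](O)[C@H](COC(C)=O)CC#CC#Cc2cc(O)c(C(C)=O)cc2O)ccc1O | intermediate
20 | (2S,3R)-2-[3-(6-acetyl-5-hydroxy-1-benzofuran-2-yl)prop-2-yn-1-yl]-3-hydroxy-3-(4-hydroxy-3-methoxyphenyl)propyl acetate | COc1cc([C@H](O)[C@H](COC(C)=O)CC#Cc2cc3cc(O)c(C(C)=O)cc3o2)ccc1O | intermediate
21 | propolis-benzofuran A, (2R,3S), 2,3-trans | COc1cc([C@@H]2OC=C(c3cc4cc(O)c(C(C)=O)cc4o3)C[C@H]2COC(C)=O)ccc1O | target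

**Step count**
Total step count: 10.
Longest linear sequence: 8 (steps 1, 2, 3, 4, 5, 6, 9, 10).

**Steps most likely to fail**

**Step 10 (new reaction).**
- Risks: ordinary 5-exo or 6-endo π-activation may compete with vinylidene formation. The acetyl group may migrate from the primary to the secondary oxygen at 110 °C. The p-hydroxybenzylic alcohol is sensitive to heat.
- The fallback uses known chemistry only. It sets out from 12 and 17 and comes back at 21.
- The phenol of 12 is acetylated (Ac2O, K2CO3, acetone, 0 °C) to (2S,3R)-3-(4-acetoxy-3-methoxyphenyl)-3-hydroxy-2-(prop-2-yn-1-yl)propyl acetate F1. This terminal alkynol is cycloisomerised by the established tungsten vinylidene method (W(CO)6, DABCO, THF, hν, 55 °C) to [(2R,3S)-2-(4-acetoxy-3-methoxyphenyl)-3,4-dihydro-2H-pyran-3-yl]methyl acetate F2. Iodination as practised for 2-iodoglycals (NIS, AgNO3 cat., MeCN, 80 °C) gives [(2R,3S)-2-(4-acetoxy-3-methoxyphenyl)-5-iodo-3,4-dihydro-2H-pyran-3-yl]methyl acetate F3. Sonogashira coupling with ethynyltrimethylsilane (PdCl2(PPh3)2, CuI, Et3N) gives [(2R,3S)-2-(4-acetoxy-3-methoxyphenyl)-5-[(trimethylsilyl)ethynyl]-3,4-dihydro-2H-pyran-3-yl]methyl acetate F4. TBAF/AcOH then gives [(2R,3S)-2-(4-acetoxy-3-methoxyphenyl)-5-ethynyl-3,4-dihydro-2H-pyran-3-yl]methyl acetate F5. Sonogashira coupling-cyclisation with 17 under the catalyst of step 9 gives [(2R,3S)-2-(4-acetoxy-3-methoxyphenyl)-5-(6-acetyl-5-hydroxy-1-benzofuran-2-yl)-3,4-dihydro-2H-pyran-3-yl]methyl acetate F6. Finally NH4OAc in aqueous MeOH removes only the phenolic acetate to give 21.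

**Step 3.**
- Risks: the aromatic aldehyde is a sluggish acceptor, the ketene can dimerise, and the sense of induction is assumed.
- The fallback replaces catalysis by an auxiliary-controlled boron aldol. It sets out from 6 and 7 and comes back at 11.
- Vanillin 6 is acylated with 7 (Et3N, CH2Cl2, 0 °C) and ester 8 is isolated. Lithiated (R)-4-benzyl-1,3-oxazolidin-2-one is acylated with 7 to (4R)-4-benzyl-3-(pent-4-ynoyl)-1,3-oxazolidin-2-one F7. Its Z-boron enolate (Bu2BOTf, Et3N, CH2Cl2, -78 °C) adds to 8 to give the Evans syn adduct 4-[(1R,2R)-2-{[(4R)-4-benzyl-2-oxo-1,3-oxazolidin-3-yl]carbonyl}-1-hydroxypent-4-yn-1-yl]-2-methoxyphenyl pent-4-ynoate F8. LiBH4 (THF/MeOH) cleaves the auxiliary and the aryl ester together to give 11.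

**Step 9.**
- Risks: the terminal diyne 18 is fragile and prone to homocoupling, and the bromophenol is a slow coupling partner.
- The fallback avoids any diyne by reversing the roles of the partners. It sets out from 12 and 17 and comes back at 20, so steps 6 and 9 are replaced.
- Bromoketone 17 and ethynyltrimethylsilane (PdCl2(PPh3)2, CuI, Et3N, DMF, 70 °C) give 1-[5-hydroxy-2-(trimethylsilyl)-1-benzofuran-6-yl]ethan-1-one F9. ICl (CH2Cl2, -78 °C) effects ipso-iododesilylation to 1-(5-hydroxy-2-iodo-1-benzofuran-6-yl)ethan-1-one F10. Room-temperature Sonogashira coupling of F10 with the terminal alkyne 12 gives 20.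

**Further compounds**
F1 | step 10 | (2S,3R)-3-(4-acetoxy-3-methoxyphenyl)-3-hydroxy-2-(prop-2-yn-1-yl)propyl acetate | COc1cc([C@H](O)[C@H](COC(C)=O)CC#C)ccc1OC(C)=O
F2 | step 10 | [(2R,3S)-2-(4-acetoxy-3-methoxyphenyl)-3,4-dihydro-2H-pyran-3-yl]methyl acetate | COc1cc([C@@H]2OC=CC[C@H]2COC(C)=O)ccc1OC(C)=O
F3 | step 10 | [(2R,3S)-2-(4-acetoxy-3-methoxyphenyl)-5-iodo-3,4-dihydro-2H-pyran-3-yl]methyl acetate | COc1cc([C@@H]2OC=C(I)C[C@H]2COC(C)=O)ccc1OC(C)=O
F4 | step 10 | [(2R,3S)-2-(4-acetoxy-3-methoxyphenyl)-5-[(trimethylsilyl)ethynyl]-3,4-dihydro-2H-pyran-3-yl]methyl acetate | COc1cc([C@@H]2OC=C(C#C[Si](C)(C)C)C[C@H]2COC(C)=O)ccc1OC(C)=O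
F5 | step 10 | [(2R,3S)-2-(4-acetoxy-3-methoxyphenyl)-5-ethynyl-3,4-dihydro-2H-pyran-3-yl]methyl acetate | COc1cc([C@@H]2OC=C(C#C)C[C@H]2COC(C)=O)ccc1OC(C)=O
F6 | step 10 | [(2R,3S)-2-(4-acetoxy-3-methoxyphenyl)-5-(6-acetyl-5-hydroxy-1-benzofuran-2-yl)-3,4-dihydro-2H-pyran-3-yl]methyl acetate | COc1cc([C@@H]2OC=C(c3cc4cc(O)c(C(C)=O)cc4o3)C[C@H]2COC(C)=O)ccc1OC(C)=O
F7 | step 3 | (4R)-4-benzyl-3-(pent-4-ynoyl)-1,3-oxazolidin-2-one | C#CCCC(=O)N1[C@H](Cc2ccccc2)COC1=O
F8 | step 3 | 4-[(1R,2R)-2-{[(4R)-4-benzyl-2-oxo-1,3-oxazolidin-3-yl]carbonyl}-1-hydroxypent-4-yn-1-yl]-2-methoxyphenyl pent-4-ynoate | C#CC[C@H]([C@@H](O)c1ccc(OC(=O)CCC#C)c(OC)c1)C(=O)N1[C@H](Cc2ccccc2)COC1=O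
F9 | step 9 | 1-[5-hydroxy-2-(trimethylsilyl)-1-benzofuran-6-yl]ethan-1-one | CC(=O)c1cc2oc([Si](C)(C)C)cc2cc1O
F10 | step 9 | 1-(5-hydroxy-2-iodo-1-benzofuran-6-yl)ethan-1-one | CC(=O)c1cc2oc(I)cc2cc1O
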